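Ring A, the carbocycle (C1 and C6 quaternary fusion carbons, C2 C(CH3)OH, C3 CH2, C4 CH–OAc, C5 CH–OBz), is disconnected at C3–C4 after retro-hydration of C2 to an exocyclic methylene. The 1,3-relationship of the C4 oxygen and C2 across the C3 methylene is the retron of a type-two intramolecular carbonyl-ene reaction: an aldehyde (C4) on the C6 side chain and an isopropenyl group on C1 of the preformed lactone/oxepene bicycle close ring A in one operation, setting the axial C4 carbinol and leaving the alkene that later takes the C2 hydroxyl. The precursor is a bridged 2,7-dioxabicyclo[4.2.1]nonenone bearing CH(OBz)CHO and C(CH3)=CH2.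

Key step: step 16

Remark: atom labels in the text are the locants of the target name and are used for the corresponding atoms of every intermediate: C1 (ring-fusion carbon bearing the ether oxygen O11 and the lactone carbonyl C12), C2, C3, C4, C5, C6 (C-methyl ring-fusion carbon), C7 (lactone CH–O13), C8=C9 (ring alkene), C10 (C(CH3)2).
Assumption: compounds 1, 7 and 8 are taken as commercial; the C1 configuration drawn for 12–14 assumes the chelated (Z)-ketene acetal and a chair transition state in step 7 and is erased in step 10.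

Step 1
Reactants: 1 methyl (4S)-2,2-dimethyl-1,3-dioxolane-4-carboxylate
Product: 3 (4R)-4-ethynyl-2,2-dimethyl-1,3-dioxolane, via (S)-glyceraldehyde acetonide 2 (not isolated)
Conditions: i-Bu2AlH, CH2Cl2, −78 °C; then MeOH, K2CO3, dimethyl (1-diazo-2-oxopropyl)phosphonate, −78 °C → rt
Reagents that add atoms: dimethyl (1-diazo-2-oxopropyl)phosphonate, CC(=O)C(=[N+]=[N-])P(=O)(OC)OC
Why: i-Bu2AlH at −78 °C stops at the aluminium hemiacetal and the configurationally labile α-alkoxy aldehyde is homologated in the same flask (Seyferth–Gilbert homologation with the Ohira–Bestmann reagent), so the chiral-pool stereocentre (future C5) is carried through unchanged.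

Step 2
Reactants: 3 (4R)-4-ethynyl-2,2-dimethyl-1,3-dioxolane
Product: 4 methyl 3-[(4R)-2,2-dimethyl-1,3-dioxolan-4-yl]prop-2-ynoate
Conditions: n-BuLi, THF, −78 °C; ClCO2Me, −78 → 0 °C
Reagents that add atoms: methyl chloroformate, COC(=O)Cl
Why: Deprotonation of the terminal alkyne and C-acylation of the lithium acetylide with a chloroformate is the standard route to ynoates and touches no stereocentre.

Step 3
Reactants: 4 methyl 3-[(4R)-2,2-dimethyl-1,3-dioxolan-4-yl]prop-2-ynoate
Product: 5 methyl (2Z)-3-[(4R)-2,2-dimethyl-1,3-dioxolan-4-yl]but-2-enoate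
Conditions: Me2CuLi (from MeLi and CuBr·SMe2), THF, −78 °C; MeOH then aq. NH4Cl at −78 °C
Reagents that add atoms: lithium dimethylcuprate, [Li+].C[Cu-]C (made in the flask from methyllithium, [Li]C, and CuBr·SMe2)
Why: syn-Carbocupration of the ynoate by the Gilman reagent (conjugate addition) and protonation of the vinylcopper at −78 °C with retention should give the (Z)-β-methyl enoate, the propargylic acetal oxygen being too poor a leaving group for allene formation.

Step 4
Reactants: 5 methyl (2Z)-3-[(4R)-2,2-dimethyl-1,3-dioxolan-4-yl]but-2-enoate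
Product: 6 (2Z)-3-[(4R)-2,2-dimethyl-1,3-dioxolan-4-yl]but-2-en-1-ol
Conditions: i-Bu2AlH (2.5 equiv), CH2Cl2, −78 °C; Rochelle salt
Reagents that add atoms: none
Why: 1,2-Reduction of the enoate by i-Bu2AlH gives the allylic alcohol with retention of the Z geometry, the acetonide keeping the cis-disposed γ-oxygen from lactonising.

Step 5
Reactants: 7 2-methylpent-4-en-2-ol; 8 bromoacetic acid
Product: 9 2-[(2-methylpent-4-en-2-yl)oxy]acetic acid
Conditions: NaH (2.2 equiv), THF, 0 °C → reflux; then aq. HCl to pH 2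
Reagents that add atoms: none
Why: Williamson etherification of the tertiary sodium alkoxide with unhindered sodium bromoacetate is the usual access to tert-alkoxyacetic acids and fixes the hindered C1–O11–C10 ether linkage at the outset.

Step 6
Reactants: 6 (2Z)-3-[(4R)-2,2-dimethyl-1,3-dioxolan-4-yl]but-2-en-1-ol; 9 2-[(2-methylpent-4-en-2-yl)oxy]acetic acid
Product: 10 (2Z)-3-[(4R)-2,2-dimethyl-1,3-dioxolan-4-yl]but-2-en-1-yl 2-[(2-methylpent-4-en-2-yl)oxy]acetate
Conditions: DCC, DMAP (cat.), CH2Cl2, 0 °C → rt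
Reagents that add atoms: none
Why: Steglich esterification joins the two fragments under neutral conditions that leave the acetonide and both alkenes untouched.

Step 7
Reactants: 10 (2Z)-3-[(4R)-2,2-dimethyl-1,3-dioxolan-4-yl]but-2-en-1-yl 2-[(2-methylpent-4-en-2-yl)oxy]acetate
Product: 12 (2S,3R)-3-[(4R)-2,2-dimethyl-1,3-dioxolan-4-yl]-3-methyl-2-[(2-methylpent-4-en-2-yl)oxy]pent-4-enoic acid, via silyl ketene acetal 11 (not isolated)
Conditions: LiN(i-Pr)2, THF, −78 °C; Me3SiCl, −78 → 50 °C; then MeOH/H2O, work-up at pH 4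
Reagents that add atoms: none
Why: Ireland–Claisen rearrangement of the chelated (Z)-silyl ketene acetal builds the quaternary C6 centre, the Z-alkene holding the allylic hydrogen in the alkene plane (A(1,3) strain) so that the new bond should form anti to the dioxolane C–O bond (Felkin–Anh-type control from the chiral-pool centre), while the C1 epimer formed is inconsequential and the homoallyl (not allyl) ether excludes a competing [2,3]-Wittig shift.

Step 8
Reactants: 12 (2S,3R)-3-[(4R)-2,2-dimethyl-1,3-dioxolan-4-yl]-3-methyl-2-[(2-methylpent-4-en-2-yl)oxy]pent-4-enoic acid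
Product: 13 tert-butyl (2S,3R)-3-[(4R)-2,2-dimethyl-1,3-dioxolan-4-yl]-3-methyl-2-[(2-methylpent-4-en-2-yl)oxy]pent-4-enoate
Conditions: t-BuOC(=NH)CCl3, cyclohexane/CH2Cl2, rt
Reagents that add atoms: tert-butyl 2,2,2-trichloroacetimidate, CC(C)(C)OC(=N)C(Cl)(Cl)Cl
Why: The carboxylic acid itself protonates the trichloroacetimidate, which transfers the tert-butyl group without added acid, so the acetonide survives and the ester becomes the latent lactone carbonyl.

Step 9
Reactants: 13 tert-butyl (2S,3R)-3-[(4R)-2,2-dimethyl-1,3-dioxolan-4-yl]-3-methyl-2-[(2-methylpent-4-en-2-yl)oxy]pent-4-enoate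
Product: 14 tert-butyl (2S,3R)-3-[(4R)-2,2-dimethyl-1,3-dioxolan-4-yl]-3,7,7-trimethyl-2,3,6,7-tetrahydrooxepine-2-carboxylate
Conditions: second-generation Grubbs catalyst (H2IMes)(PCy3)Cl2Ru=CHPh (5 mol %), CH2Cl2 (5 mM), 40 °C
Reagents that add atoms: none
Why: Ring-closing metathesis of the two terminal alkenes closes the seven-membered oxepene with loss of ethene, the only competing pairing being intermolecular and suppressed by dilution.

Step 10
Reactants: 14 tert-butyl (2S,3R)-3-[(4R)-2,2-dimethyl-1,3-dioxolan-4-yl]-3,7,7-trimethyl-2,3,6,7-tetrahydrooxepine-2-carboxylate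
Product: 15 tert-butyl (2S,3R)-2-acetyl-3-[(4R)-2,2-dimethyl-1,3-dioxolan-4-yl]-3,7,7-trimethyl-2,3,6,7-tetrahydrooxepine-2-carboxylate
Conditions: LiN(i-Pr)2, THF, −78 °C; AcCl, −78 °C
Reagents that add atoms: acetyl chloride, CC(=O)Cl
Why: C-Acylation of a lithium ester enolate by an acid chloride should bring the acetyl group in anti to the dioxolanyl group on the adjacent quaternary C6 (syn to the C6 methyl), which sets the quaternary C1 centre with the ester on the face from which it can later bridge to C7.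

Step 11
Reactants: 15 tert-butyl (2S,3R)-2-acetyl-3-[(4R)-2,2-dimethyl-1,3-dioxolan-4-yl]-3,7,7-trimethyl-2,3,6,7-tetrahydrooxepine-2-carboxylate
Product: 17 (1S,6S,9R)-1-acetyl-9-[(4R)-2,2-dimethyl-1,3-dioxolan-4-yl]-3,3,9-trimethyl-2,7-dioxabicyclo[4.2.1]non-4-en-8-one, via selenide 16 (not isolated)
Conditions: PhSeCl, CH2Cl2, −78 → 0 °C; then pyridine, 30% aq. H2O2, 0 °C → rt
Reagents that add atoms: none
Why: Selenolactonisation followed by selenoxide syn-elimination: the ester carbonyl opens the seleniranium ion at C7 in a 5-exo anti addition (loss of tert-butyl chloride) that is possible only on the ring face carrying the ester, so C7 is set by the bridging, and the selenoxide then eliminates away from the oxygen-bearing carbon to place the alkene at C8=C9.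

Step 12
Reactants: 17 (1S,6S,9R)-1-acetyl-9-[(4R)-2,2-dimethyl-1,3-dioxolan-4-yl]-3,3,9-trimethyl-2,7-dioxabicyclo[4.2.1]non-4-en-8-one
Product: 18 (1R,6S,9R)-9-[(4R)-2,2-dimethyl-1,3-dioxolan-4-yl]-3,3,9-trimethyl-1-(prop-1-en-2-yl)-2,7-dioxabicyclo[4.2.1]non-4-en-8-one
Conditions: Ph3PCH3Br, KN(SiMe3)2, THF, 0 °C; then 17, 0 °C → rt
Reagents that add atoms: methyltriphenylphosphonium bromide, C[P+](c1ccccc1)(c1ccccc1)c1ccccc1.[Br-]
Why: Wittig methylenation of the only ketone should be clean because the lactone is far less electrophilic toward the ylide and retro-Claisen cleavage is blocked, the leaving group being a bridgehead enolate.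

Step 13
Reactants: 18 (1R,6S,9R)-9-[(4R)-2,2-dimethyl-1,3-dioxolan-4-yl]-3,3,9-trimethyl-1-(prop-1-en-2-yl)-2,7-dioxabicyclo[4.2.1]non-4-en-8-one
Product: 19 (1R,6S,9S)-9-[(1R)-1,2-dihydroxyethyl]-3,3,9-trimethyl-1-(prop-1-en-2-yl)-2,7-dioxabicyclo[4.2.1]non-4-en-8-one
Conditions: AcOH/H2O (4:1), 40 °C
Reagents that add atoms: none
Why: Mild aqueous-acid hydrolysis of the isopropylidene acetal should spare the tertiary ether and the lactone, acyl transfer to the new hydroxyls being disfavoured by the strained bicyclic orthoacid it would require.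

Step 14
Reactants: 19 (1R,6S,9S)-9-[(1R)-1,2-dihydroxyethyl]-3,3,9-trimethyl-1-(prop-1-en-2-yl)-2,7-dioxabicyclo[4.2.1]non-4-en-8-one
Product: 21 (1R)-2-hydroxy-1-[(1R,6S,9R)-3,3,9-trimethyl-8-oxo-1-(prop-1-en-2-yl)-2,7-dioxabicyclo[4.2.1]non-4-en-9-yl]ethyl benzoate, via cyclic orthobenzoate 20 (not isolated)
Conditions: PhC(OMe)3, camphorsulfonic acid (cat.), CH2Cl2, rt; then AcOH/H2O (4:1), 0 °C
Reagents that add atoms: trimethyl orthobenzoate, COC(OC)(OC)c1ccccc1; water, O
Why: Cyclic orthoester formation and kinetically controlled hydrolysis through the 2-phenyl-1,3-dioxolan-2-ylium ion should release the less hindered primary hydroxyl and leave the benzoate on the secondary C5 oxygen (regioselective monoacylation of a 1,2-diol) without touching the stereocentre.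

Step 15
Reactants: 21 (1R)-2-hydroxy-1-[(1R,6S,9R)-3,3,9-trimethyl-8-oxo-1-(prop-1-en-2-yl)-2,7-dioxabicyclo[4.2.1]non-4-en-9-yl]ethyl benzoate
Product: 22 (1R)-2-oxo-1-[(1R,6S,9R)-3,3,9-trimethyl-8-oxo-1-(prop-1-en-2-yl)-2,7-dioxabicyclo[4.2.1]non-4-en-9-yl]ethyl benzoate
Conditions: Dess–Martin periodinane, CH2Cl2, 0 °C → rt
Reagents that add atoms: none
Why: Dess–Martin oxidation of the primary alcohol under near-neutral conditions should give the α-benzoyloxy aldehyde without epimerisation at C5 or acyl migration.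

Step 16
Reactants: 22 (1R)-2-oxo-1-[(1R,6S,9R)-3,3,9-trimethyl-8-oxo-1-(prop-1-en-2-yl)-2,7-dioxabicyclo[4.2.1]non-4-en-9-yl]ethyl benzoate
Product: 23 (1R,4S,5R,6R,7S)-4-hydroxy-6,10,10-trimethyl-2-methylidene-12-oxo-11,13-dioxatricyclo[5.4.2.0^1,6]tridec-8-en-5-yl benzoate
Conditions: Me2AlCl (2 equiv), CH2Cl2, −78 → −20 °C; aq. NaHCO3/Rochelle salt
Reagents that add atoms: none
Why: Me2AlCl activates the C4 aldehyde, the CH2 terminus of the C1 isopropenyl group bonds to C4 while the carbonyl oxygen takes a hydrogen from the isopropenyl methyl through a six-centre transition state, a concerted type-two intramolecular carbonyl-ene reaction whose closest precedent is the Me2AlCl-promoted cyclisation of 5-methylhex-5-enals to 3-methylenecyclohexanols. Ring A is the only ring closed, by C3–C4 bond formation that is exo at the carbonyl and endo at the alkene (both ene carbons C2 and C3 become ring members), giving a six-membered ring fused at C1–C6. The one new stereocentre, C4, is controlled by transition-state geometry: the bicycle fixes the chair of the forming ring (C5 benzoate equatorial, C6 methyl axial) and the hydrogen shift is possible only when the aldehyde oxygen is axial, so the alkoxide should be delivered syn to the C6 methyl as the target requires. The step needs site selectivity for the isopropenyl group over the C8=C9 alkene, secured because that alkene is 1,2-disubstituted, deactivated by two allylic oxygens and held away from the aldehyde by the bicycle. It also needs the ene pathway to win over stepwise Prins ionisation and over ionisation of the tertiary allylic ether, which the weakly acidic, proton-scavenging Me2AlCl at low temperature should secure.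

Step 17
Reactants: 23 (1R,4S,5R,6R,7S)-4-hydroxy-6,10,10-trimethyl-2-methylidene-12-oxo-11,13-dioxatricyclo[5.4.2.0^1,6]tridec-8-en-5-yl benzoate
Product: 24 (1R,4S,5R,6R,7S)-4-(acetyloxy)-6,10,10-trimethyl-2-methylidene-12-oxo-11,13-dioxatricyclo[5.4.2.0^1,6]tridec-8-en-5-yl benzoate
Conditions: Ac2O, DMAP, pyridine, CH2Cl2, rt
Reagents that add atoms: acetic anhydride, CC(=O)OC(C)=O
Why: DMAP-catalysed acetylation of the only free hydroxyl (secondary, C4) should proceed before any benzoate migration can occur.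

Step 18
Reactants: 24 (1R,4S,5R,6R,7S)-4-(acetyloxy)-6,10,10-trimethyl-2-methylidene-12-oxo-11,13-dioxatricyclo[5.4.2.0^1,6]tridec-8-en-5-yl benzoate
Product: 25 (1S,2S,4S,5R,6R,7S)-4-(acetyloxy)-2-hydroxy-2,6,10,10-tetramethyl-12-oxo-11,13-dioxatricyclo[5.4.2.0^1,6]tridec-8-en-5-yl benzoate (target)
Conditions: Co(acac)2 (20 mol %), PhSiH3, O2 (1 atm), THF/i-PrOH, rt
Reagents that add atoms: dioxygen, O=O
Why: Mukaiyama hydration (metal-hydride hydrogen-atom transfer) should add hydrogen to the CH2 terminus of the 1,1-disubstituted alkene in preference to the hindered, electron-poor C8=C9 alkene, and dioxygen should trap the tertiary C2 radical from the equatorial side because the axial face is screened by the syn-axial C6 methyl and C4 acetoxy groups, giving the equatorial hydroxyl and axial methyl of the target.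

Compound list
1 | methyl (4S)-2,2-dimethyl-1,3-dioxolane-4-carboxylate | COC(=O)[C@H]1OC(C)(C)OC1 | starting material
2 | (4S)-2,2-dimethyl-1,3-dioxolane-4-carbaldehyde | O=C[C@H]1OC(C)(C)OC1 | intermediate (not isolated)
3 | (4R)-4-ethynyl-2,2-dimethyl-1,3-dioxolane | C#C[C@H]1OC(C)(C)OC1 | intermediate
4 | methyl 3-[(4R)-2,2-dimethyl-1,3-dioxolan-4-yl]prop-2-ynoate | COC(=O)C#C[C@H]1OC(C)(C)OC1 | intermediate
5 | methyl (2Z)-3-[(4R)-2,2-dimethyl-1,3-dioxolan-4-yl]but-2-enoate | COC(=O)/C=C(/C)[C@H]1OC(C)(C)OC1 | intermediate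
6 | (2Z)-3-[(4R)-2,2-dimethyl-1,3-dioxolan-4-yl]but-2-en-1-ol | OC/C=C(/C)[C@H]1OC(C)(C)OC1 | intermediate
7 | 2-methylpent-4-en-2-ol | C=CCC(C)(C)O | starting material
8 | bromoacetic acid | OC(=O)CBr | starting material
9 | 2-[(2-methylpent-4-en-2-yl)oxy]acetic acid | C=CCC(C)(C)OCC(=O)O | intermediate
10 | (2Z)-3-[(4R)-2,2-dimethyl-1,3-dioxolan-4-yl]but-2-en-1-yl 2-[(2-methylpent-4-en-2-yl)oxy]acetate | C=CCC(C)(C)OCC(=O)OC/C=C(/C)[C@H]1OC(C)(C)OC1 | intermediate
11 | (Z)-O-trimethylsilyl ketene acetal of 10 (Me3SiO cis to the ether oxygen) | C=CCC(C)(C)O/C=C(\O[Si](C)(C)C)OC/C=C(/C)[C@H]1OC(C)(C)OC1 | intermediate (not isolated)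
12 | (2S,3R)-3-[(4R)-2,2-dimethyl-1,3-dioxolan-4-yl]-3-methyl-2-[(2-methylpent-4-en-2-yl)oxy]pent-4-enoic acid | OC(=O)[C@@H](OC(C)(C)CC=C)[C@](C)(C=C)[C@H]1OC(C)(C)OC1 | intermediate
13 | tert-butyl (2S,3R)-3-[(4R)-2,2-dimethyl-1,3-dioxolan-4-yl]-3-methyl-2-[(2-methylpent-4-en-2-yl)oxy]pent-4-enoate | CC(C)(C)OC(=O)[C@@H](OC(C)(C)CC=C)[C@](C)(C=C)[C@H]1OC(C)(C)OC1 | intermediate
14 | tert-butyl (2S,3R)-3-[(4R)-2,2-dimethyl-1,3-dioxolan-4-yl]-3,7,7-trimethyl-2,3,6,7-tetrahydrooxepine-2-carboxylate | CC(C)(C)OC(=O)[C@H]1OC(C)(C)CC=C[C@]1(C)[C@H]2OC(C)(C)OC2 | intermediate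
15 | tert-butyl (2S,3R)-2-acetyl-3-[(4R)-2,2-dimethyl-1,3-dioxolan-4-yl]-3,7,7-trimethyl-2,3,6,7-tetrahydrooxepine-2-carboxylate | CC(=O)[C@@]1(C(=O)OC(C)(C)C)OC(C)(C)CC=C[C@]1(C)[C@H]2OC(C)(C)OC2 | intermediate
16 | (1S,5R,6R,9S)-1-acetyl-9-[(4R)-2,2-dimethyl-1,3-dioxolan-4-yl]-3,3,9-trimethyl-5-(phenylselanyl)-2,7-dioxabicyclo[4.2.1]nonan-8-one | CC(=O)[C@]12OC(C)(C)C[C@@H]([Se]c3ccccc3)[C@H](OC1=O)[C@]2(C)[C@H]1OC(C)(C)OC1 | intermediate (not isolated)
17 | (1S,6S,9R)-1-acetyl-9-[(4R)-2,2-dimethyl-1,3-dioxolan-4-yl]-3,3,9-trimethyl-2,7-dioxabicyclo[4.2.1]non-4-en-8-one | CC(=O)[C@]12OC(C)(C)C=C[C@H](OC1=O)[C@]2(C)[C@H]1OC(C)(C)OC1 | intermediate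
18 | (1R,6S,9R)-9-[(4R)-2,2-dimethyl-1,3-dioxolan-4-yl]-3,3,9-trimethyl-1-(prop-1-en-2-yl)-2,7-dioxabicyclo[4.2.1]non-4-en-8-one | CC(=C)[C@]12OC(C)(C)C=C[C@H](OC1=O)[C@]2(C)[C@H]1OC(C)(C)OC1 | intermediate
19 | (1R,6S,9S)-9-[(1R)-1,2-dihydroxyethyl]-3,3,9-trimethyl-1-(prop-1-en-2-yl)-2,7-dioxabicyclo[4.2.1]non-4-en-8-one | CC(=C)[C@]12OC(C)(C)C=C[C@H](OC1=O)[C@]2(C)[C@H](CO)O | intermediate
20 | (1R,6S,9R)-9-[(4R)-2-methoxy-2-phenyl-1,3-dioxolan-4-yl]-3,3,9-trimethyl-1-(prop-1-en-2-yl)-2,7-dioxabicyclo[4.2.1]non-4-en-8-one (both orthoester epimers) | CC(=C)[C@]12OC(C)(C)C=C[C@H](OC1=O)[C@]2(C)[C@H]1OC(OC)(c2ccccc2)OC1 | intermediate (not isolated)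
21 | (1R)-2-hydroxy-1-[(1R,6S,9R)-3,3,9-trimethyl-8-oxo-1-(prop-1-en-2-yl)-2,7-dioxabicyclo[4.2.1]non-4-en-9-yl]ethyl benzoate | CC(=C)[C@]12OC(C)(C)C=C[C@H](OC1=O)[C@]2(C)[C@H](CO)OC(=O)c1ccccc1 | intermediate
22 | (1R)-2-oxo-1-[(1R,6S,9R)-3,3,9-trimethyl-8-oxo-1-(prop-1-en-2-yl)-2,7-dioxabicyclo[4.2.1]non-4-en-9-yl]ethyl benzoate | CC(=C)[C@]12OC(C)(C)C=C[C@H](OC1=O)[C@]2(C)[C@H](C=O)OC(=O)c1ccccc1 | intermediate
23 | (1R,4S,5R,6R,7S)-4-hydroxy-6,10,10-trimethyl-2-methylidene-12-oxo-11,13-dioxatricyclo[5.4.2.0^1,6]tridec-8-en-5-yl benzoate | O[C@H]1CC(=C)[C@]23OC(C)(C)C=C[C@H](OC2=O)[C@]3(C)[C@H]1OC(=O)c1ccccc1 | intermediate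
24 | (1R,4S,5R,6R,7S)-4-(acetyloxy)-6,10,10-trimethyl-2-methylidene-12-oxo-11,13-dioxatricyclo[5.4.2.0^1,6]tridec-8-en-5-yl benzoate | CC(=O)O[C@H]1CC(=C)[C@]23OC(C)(C)C=C[C@H](OC2=O)[C@]3(C)[C@H]1OC(=O)c1ccccc1 | intermediate
25 | (1S,2S,4S,5R,6R,7S)-4-(acetyloxy)-2-hydroxy-2,6,10,10-tetramethyl-12-oxo-11,13-dioxatricyclo[5.4.2.0^1,6]tridec-8-en-5-yl benzoate | CC(=O)O[C@H]1C[C@](C)(O)[C@]23OC(C)(C)C=C[C@H](OC2=O)[C@]3(C)[C@H]1OC(=O)c1ccccc1 | target

Total step count: 18. Longest linear sequence: 17 steps (steps 1–4 and 6–18, from compound 1); step 5 prepares the second fragment.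

Steps most likely to fail

Step 16. The chair ene transition state carries three syn-axial groups (C6 methyl, the C4 oxygen and the reacting methyl), so stepwise Prins ionisation with poor facial selectivity at C4 may take over and deliver the equatorial carbinol. The fallback sets out from 22 and returns at 23: the closure is run without stereocontrol and the (1R,4R,5R,6R,7S) C4-epimeric alcohol F1 is accepted, it is oxidised with Dess–Martin periodinane to the β,γ-unsaturated ketone F2, and this is reduced with LiBH(s-Bu)3 at −78 °C, where the bulky hydride should attack from the equatorial direction (the axial face being blocked by the C6 methyl) to give the axial alcohol 23.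

Step 10. O-acylation of the congested enolate, or failure to build the second of two adjacent quaternary centres, may prevail. The fallback sets out from 14 and returns at 15: the same lithium enolate is trapped with acetaldehyde, a smaller electrophile that can only react at carbon, to give the 1-hydroxyethyl adduct F3 (either carbinol epimer), which is oxidised with Dess–Martin periodinane to 15.

Step 18. Capture of the C2 radical from the axial face, or hydrogen-atom transfer to the ring alkene, would erode selectivity. The fallback sets out from 24 and returns at 25: dimethyldioxirane should epoxidise the exocyclic alkene from the equatorial direction to give the C2 spiro-epoxide F4, MgI2 should open it at the CH2 terminus to the iodohydrin F5, and Bu3SnH with azobisisobutyronitrile should remove the iodine by a radical chain to give 25.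

Further compounds
F1 | step 16 | (1R,4R,5R,6R,7S)-4-hydroxy-6,10,10-trimethyl-2-methylidene-12-oxo-11,13-dioxatricyclo[5.4.2.0^1,6]tridec-8-en-5-yl benzoate (C4 epimer of 23) | O[C@@H]1CC(=C)[C@]23OC(C)(C)C=C[C@H](OC2=O)[C@]3(C)[C@H]1OC(=O)c1ccccc1
F2 | step 16 | (1R,5R,6R,7S)-6,10,10-trimethyl-2-methylidene-4,12-dioxo-11,13-dioxatricyclo[5.4.2.0^1,6]tridec-8-en-5-yl benzoate | O=C1CC(=C)[C@]23OC(C)(C)C=C[C@H](OC2=O)[C@]3(C)[C@H]1OC(=O)c1ccccc1
F3 | step 10 | tert-butyl (2S,3R)-3-[(4R)-2,2-dimethyl-1,3-dioxolan-4-yl]-2-(1-hydroxyethyl)-3,7,7-trimethyl-2,3,6,7-tetrahydrooxepine-2-carboxylate (either carbinol epimer) | CC(O)[C@@]1(C(=O)OC(C)(C)C)OC(C)(C)CC=C[C@]1(C)[C@H]2OC(C)(C)OC2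
F4 | step 18 | C2 spiro-epoxide of 24, epoxide oxygen equatorial (2R), other centres as in 25 | CC(=O)O[C@H]1C[C@@]2(CO2)[C@]34OC(C)(C)C=C[C@H](OC3=O)[C@]4(C)[C@H]1OC(=O)c1ccccc1
F5 | step 18 | (1S,2S,4S,5R,6R,7S)-4-(acetyloxy)-2-hydroxy-2-(iodomethyl)-6,10,10-trimethyl-12-oxo-11,13-dioxatricyclo[5.4.2.0^1,6]tridec-8-en-5-yl benzoate | CC(=O)O[C@H]1C[C@](CI)(O)[C@]23OC(C)(C)C=C[C@H](OC2=O)[C@]3(C)[C@H]1OC(=O)c1ccccc1
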